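I began with the gap. The flask is the south run carried on, and crystals count inside target.

| flask | substrate | remark | time |
|---|---|---|---|
| south | 3 M | the very flask that is asked about, followed so far |  |
| flask | 3.0 M |  | 50 h |

south run (percent of the substrate charged)

| time / h | isomer of the product A / % | target / % | substrate / % |
|---|---|---|---|
| 0.250 | 0.3 | 9.6 | 90.2 |
| 0.833 | 0 | 26.2 | 70.9 |
| 1.33 | 0 | 37.3 | 60.5 |
| 2.00 | 0.6 | 48.1 | 48.0 |
| 3.00 | 0.4 | 59.9 | 36.1 |
| 4.00 | 1.7 | 67.8 | 28.4 |

(readings scatter by 0.5 percentage points)

- for target the crystals are counted in
- as a solid, counted per litre of solution: crystals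
- on the list of suspects stand: substrate <-> target; crystals <-> target; substrate <-> isomer of the product A; target <-> isomer of the product B

* ratio of isomer of the product A to target at 2.5 min
* ratio of isomer of the product A to target at 50 h
* which of isomer of the product A and target there is more of at 50 h

The gap is what substrate, target and isomer of the product A leave unaccounted for, and I took it for isomer of the product B. In the south run target rose from 26.2% at 0.833 h to 67.8% at 4.00 h, yet the gap went from 2.90% to 2.10%. I read this as c(dissolved target) standing still while crystals took the excess, a fast pre-equilibrium with the solid. The way back from dissolved target to substrate is then a constant feed, and substrate falls first-order towards a floor, which the evenly spaced substrate readings at 2.00 h, 3.00 h and 4.00 h give, with their scatter: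

floor = (first × third − second × second) / (first + third − 2 × second) = 14.3%

I called the floor concentration, the c(substrate) standing against saturated solution, and it came to 0.428 M. Isomer of the product A rests on one reading, with scatter 0.5 percentage points, over the area under substrate up to 4.00 h:

k = 1.7% / 2.14 h = 0.00794 /h

ratio at 2.5 min = 0.00794 /h / 0.413 /h = 0.0192

at 50 h: isomer of the product A 6.92%, target 76.7%, ratio 0.0902

The forecast gave 0.011 and 0.065, lower than my figures, with target ahead, in its words “Target clearly leads.”

The flask gave 0.0198 and 0.108, with 8.00% isomer of the product A against 74.2% target.

    substrate ⇌ target (K = 1.50, k = 0.450 /h)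
    crystals ⇌ target, rate k2*(cs2 - [target]) while solid is left; crystals form when [target] > cs2 (solubility = 0.700 M, k = 52.0 /h)
    substrate ⇌ isomer of the product A (K = 6.70, k = 0.00880 /h)
    target ⇌ isomer of the product B (K = 0.110, k = 0.190 /h)

This flask held substrate at 15.3% at 25.0 h and 15.3% at 50.0 h, which is 0.458 M beside my 0.428 M. The neighbouring flask, charged with 1.8 M of substrate, takes the same 0.428 M as 23.8% of its charge. It held 25.5% substrate at 50.0 h, with crystals at 19.3%, and its ratio of isomer of the product A to target stood at 0.207.

All runs were computed for an exercise; the scatter is artificial.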